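**Retrosynthetic overview**
1. Numbering: ring B is the 1,2-dioxane O1–O2–C3(H, propanoate arm)–C4–C5–C6(CH3, chain); ring A is the cyclohexane C1'(OH)–C2'(=CH2)…C6'(CH3)2. The last C–C disconnection is the exocyclic CH2–C6 bond. It gives a ring A ethylzinc reagent (C11) and a ring B 6-methoxy peroxyketal ester (C10).
2. Enabling feature: C6 is bonded to O1 of the O1–O2 bridge of ring B. At the ketal level (C6–OCH3) it ionises to a cyclic peroxycarbenium ion C6=O1(+)–O2. The C3 arm lies 1,4 across ring B and cis to the bond to be made, which is the outcome expected for axial attack on the half-chair cation.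
3. Ring B: an Evans syn aldol sets C2 and a C3 carbinol of inverted sense. Ozonolysis in methanol gives a hydroperoxy ketal, whose peroxide anion displaces the C3 mesylate (6-exo-tet, inversion).
4. Ring A is bought with beta-cyclocitral. Katsuki–Sharpless epoxidation sets C1'–O, epoxide-to-allylic-alcohol isomerisation makes C2'=CH2, and methylenation plus hydrozirconation–iodination add the terminal CH2–I.
5. Order of ring events: ring A is present from the start, ring B is closed in step 6, the rings are joined in step 16, and desilylation follows in step 17.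

Key step: step 16

Remark: the ketal carbon C6 arises as a mixture of epimers in step 6 and carries no stereo label in the SMILES until step 16, where both epimers give the same cation.

**Ring B fragment**

Step 1
Reactants: 1 ethyl 4-methylpent-4-enoate
Product: 2 4-methylpent-4-enal
Conditions: i-Bu2AlH, CH2Cl2, −78 °C; aq. potassium sodium tartrate
Reagents that add atoms: none
Why: Partial ester reduction with i-Bu2AlH stops at the aluminium hemiacetal at −78 °C, which releases the aldehyde only on work-up, and no stereocentre is involved.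

Step 2
Reactants: 3 (4S)-4-benzyl-3-propanoyl-1,3-oxazolidin-2-one; 2 4-methylpent-4-enal
Product: 5 (4S)-4-benzyl-3-[(2S,3R)-3-hydroxy-2,6-dimethylhept-6-enoyl]-1,3-oxazolidin-2-one, via dibutylboron Z-enolate 4 (not isolated)
Conditions: Bu2BOTf, Et3N, CH2Cl2, −78 to 0 °C; 2, −78 to 0 °C; pH 7 buffer, MeOH, 30% H2O2, 0 °C
Reagents that add atoms: none
Why: Evans syn aldol reaction, in which the Z-boron enolate reacts through a Zimmerman–Traxler chair on the face remote from the benzyl group and sets C2 as S and the carbinol C3 as R, the latter on purpose opposite to the target because step 6 inverts it.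

Step 3
Reactants: 5 aldol adduct
Product: 6 (2R,3R)-2,6-dimethylhept-6-ene-1,3-diol
Conditions: LiBH4, THF/MeOH, 0 °C; aq. NaOH
Reagents that add atoms: none
Why: Reductive removal of the Evans auxiliary leaves both stereocentres untouched and removes the acidifying carbonyl group, so that the later sulfonate cannot be lost by E1cB elimination.

Step 4
Reactants: 6 diol
Product: 7 (2R,3R)-1-[tert-butyl(dimethyl)silyl]oxy-2,6-dimethylhept-6-en-3-ol
Conditions: TBSCl, imidazole, CH2Cl2, 0 °C
Reagents that add atoms: tert-butyldimethylsilyl chloride CC(C)(C)[Si](C)(C)Cl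
Why: Sterically controlled monosilylation should take the primary hydroxyl group and leave the branched secondary one free.

Step 5
Reactants: 7 silyl ether
Product: 8 (2R,3R)-1-[tert-butyl(dimethyl)silyl]oxy-2,6-dimethylhept-6-en-3-yl methanesulfonate
Conditions: MsCl, Et3N, CH2Cl2, 0 °C
Reagents that add atoms: methanesulfonyl chloride CS(=O)(=O)Cl
Why: Mesylation forms only an O–S bond, so the configuration at C3 is retained and a leaving group is installed.

Step 6
Reactants: 8 mesylate
Product: 10 tert-butyl{(2R)-2-[(3S)-6-methoxy-6-methyl-1,2-dioxan-3-yl]propoxy}dimethylsilane, via hydroperoxy ketal 9 (not isolated)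
Conditions: O3, CH2Cl2/MeOH, −78 °C; O2 purge, concentrate; KOt-Bu, 18-crown-6, THF, 0 °C
Reagents that add atoms: ozone [O-][O+]=O; methanol CO
Why: Criegee ozonolysis of the 1,1-disubstituted alkene in methanol gives the ketone O-oxide, which methanol traps as hydroperoxy ketal 9, and its potassium peroxide anion then displaces the secondary mesylate in an intramolecular 6-exo-tet SN2 reaction with inversion, a known entry to 3-alkoxy-1,2-dioxanes that closes ring B and sets C3 as S.

Step 7
Reactants: 10 silyl-protected dioxane
Product: 11 (2R)-2-[(3S)-6-methoxy-6-methyl-1,2-dioxan-3-yl]propan-1-ol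
Conditions: TBAF, THF, 0 °C
Reagents that add atoms: none
Why: Fluoride-mediated desilylation is tolerated by dialkyl peroxides and by the acid-labile peroxyketal.

Step 8
Reactants: 11 dioxane alcohol
Product: 13 methyl (2S)-2-[(3S)-6-methoxy-6-methyl-1,2-dioxan-3-yl]propanoate, via carboxylic acid 12 (not isolated)
Conditions: TEMPO (cat.), PhI(OAc)2, MeCN/H2O, rt; then TMSCHN2, toluene/MeOH, 0 °C
Reagents that add atoms: water O; (trimethylsilyl)diazomethane C[Si](C)(C)C=[N+]=[N-]
Why: Oxoammonium oxidation (TEMPO/PhI(OAc)2) of the primary alcohol to the acid does not touch the O–O bond, and esterification with the diazoalkane is base-free, so C2 is not epimerised and no retro-oxa-Michael opening can occur.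

**Ring A fragment**

Step 9
Reactants: 14 beta-cyclocitral (2,6,6-trimethylcyclohex-1-ene-1-carbaldehyde)
Product: 15 (2,6,6-trimethylcyclohex-1-en-1-yl)methanol
Conditions: NaBH4, MeOH, 0 °C
Reagents that add atoms: none
Why: Borohydride 1,2-reduction of the hindered enal gives the allylic alcohol needed for directed epoxidation.

Step 10
Reactants: 15 beta-cyclogeraniol
Product: 16 [(1R,6R)-2,2,6-trimethyl-7-oxabicyclo[4.1.0]heptan-1-yl]methanol
Conditions: Ti(OiPr)4 (cat.), D-(−)-diethyl tartrate (cat.), t-BuOOH, 4 Å MS, CH2Cl2, −20 °C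
Reagents that add atoms: tert-butyl hydroperoxide CC(C)(C)OO
Why: Katsuki–Sharpless asymmetric epoxidation, in which the D-(−)-tartrate catalyst delivers oxygen to the alkene face that gives the (1R,6R)-epoxide and so fixes the C1'–O bond that is kept to the end.

Step 11
Reactants: 16 epoxy alcohol
Product: 17 (1S)-1-(hydroxymethyl)-2,2-dimethyl-6-methylidenecyclohexan-1-ol
Conditions: Et2Al(TMP) [from 2,2,6,6-tetramethylpiperidine, n-BuLi, Et2AlCl; TMP = 2,2,6,6-tetramethylpiperidide], toluene, 0 °C to rt; aq. potassium sodium tartrate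
Reagents that add atoms: none
Why: Aluminium-amide-mediated epoxide-to-allylic-alcohol isomerisation is a syn elimination in which the bulky amide takes the least hindered beta-proton (the methyl group), so the C–O bond at the methyl-bearing carbon breaks while the C1'–O bond and its configuration stay.

Step 12
Reactants: 17 ene-diol
Product: 18 triethyl{[(1S)-2,2-dimethyl-6-methylidene-1-(triethylsilyloxy)cyclohexyl]methoxy}silane
Conditions: TESOTf, 2,6-lutidine, CH2Cl2, −78 to 0 °C
Reagents that add atoms: triethylsilyl triflate CC[Si](CC)(CC)OS(=O)(=O)C(F)(F)F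
Why: Silylation with the silyl triflate and a hindered base is strong enough for the tertiary allylic alcohol and does not ionise it at low temperature.

Step 13
Reactants: 18 bis(silyl ether)
Product: 19 (1S)-2,2-dimethyl-6-methylidene-1-(triethylsilyloxy)cyclohexane-1-carbaldehyde
Conditions: (COCl)2, DMSO, CH2Cl2, −78 to −40 °C; Et3N, −78 °C to rt
Reagents that add atoms: none
Why: Swern oxidation converts primary triethylsilyl ethers directly into aldehydes, while the hindered tertiary silyl ether survives and the product has no alpha-hydrogen to scramble.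

Step 14
Reactants: 19 aldehyde
Product: 20 {[(1S)-1-ethenyl-2,2-dimethyl-6-methylidenecyclohexyl]oxy}triethylsilane
Conditions: Ph3PCH3Br, KOt-Bu, THF, 0 °C to rt
Reagents that add atoms: methyltriphenylphosphonium bromide C[P+](c1ccccc1)(c1ccccc1)c1ccccc1.[Br-]
Why: Wittig methylenation with the small unstabilised ylide tolerates the neopentyl-type aldehyde and adds the carbon that will become the chain terminus.

Step 15
Reactants: 20 vinyl carbinol silyl ether
Product: 22 triethyl{[(1S)-1-(2-iodoethyl)-2,2-dimethyl-6-methylidenecyclohexyl]oxy}silane, via alkylzirconocene chloride 21 (not isolated)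
Conditions: Cp2Zr(H)Cl, THF, rt; I2, 0 °C
Reagents that add atoms: iodine II
Why: Hydrozirconation–iodination, in which Cp2Zr(H)Cl adds much faster to the monosubstituted vinyl group than to the 1,1-disubstituted ring alkene, places zirconium on the terminal carbon, and iodinolysis gives the primary iodide.

**Union and end game**

Step 16
Reactants: 22 ring A iodide; 13 ring B peroxyketal ester
Product: 25 methyl (2S)-2-[(3S,6R)-6-{2-[(1S)-2,2-dimethyl-6-methylidene-1-(triethylsilyloxy)cyclohexyl]ethyl}-6-methyl-1,2-dioxan-3-yl]propanoate, via dialkylzinc 23 (not isolated), via peroxycarbenium triflate 24 (not isolated)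
Conditions: 22 (2 equiv), Et2Zn, CuI (cat.), neat, 50 °C, then volatiles off in vacuo; 13 (1 equiv), TMSOTf, CH2Cl2, −78 °C; H2O quench
Reagents that add atoms: none
Why: Proposed new method: copper-catalysed iodine–zinc exchange turns 22 into the salt-free dialkylzinc 23, TMSOTf removes the C6 methoxy group of 13 as TMSOMe, and the cyclic peroxycarbenium ion 24 (C6=O1(+)–O2) is captured at C6 by one primary alkyl group of 23, so the CH2–C6 bond, the fully substituted peroxy carbon and the whole carbon skeleton arise in one operation. The closest known reaction types are the Lewis-acid-mediated substitution of 3-alkoxy-1,2-dioxanes and 3-alkoxy-1,2-dioxolanes by allylsilanes and silyl ketene acetals through peroxycarbenium ions, and the TMSOTf-promoted coupling of dialkylzincs with six-membered cyclic oxocarbenium ions made from alpha-acetoxy ethers; new is the pairing of an sp3 zinc nucleophile with a peroxycarbenium ion. No ring is closed, and ring B is carried through intact. The new stereocentre C6 is controlled by C3: in the half-chair cation (C5, C6, O1 and O2 coplanar) the C3 arm sits pseudo-equatorial, and stereoelectronically preferred axial attack through a chair-like transition state should place the incoming chain axial and cis to that arm (6R) with the methyl group equatorial, whichever C6 epimer of 13 was ionised. The step needs loss of the exocyclic methoxy group instead of ring opening, attack at carbon instead of at peroxide oxygen, and alkyl transfer instead of beta-hydride transfer or proton loss from 24. The higher basicity of the methoxy oxygen, the low basicity and oxophilicity of a diorganozinc at −78 °C (organolithium and Grignard reagents attack the O–O bond), the absence of halide salts and amine bases, and the far faster ionisation of a ketal than of the tertiary allylic silyl ether should secure this.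

Step 17
Reactants: 25 silyl-protected coupling product
Product: 26 methyl (2S)-2-[(3S,6R)-6-{2-[(1S)-1-hydroxy-2,2-dimethyl-6-methylidenecyclohexyl]ethyl}-6-methyl-1,2-dioxan-3-yl]propanoate
Conditions: HF·pyridine, pyridine, THF, 0 °C
Reagents that add atoms: none
Why: Fluoride-mediated desilylation under buffered non-basic conditions avoids retro-oxa-Michael opening and Kornblum–DeLaMare fragmentation of the beta-peroxy ester, and the pyridine buffer should keep the tertiary allylic alcohol from ionising.

**Compound list**
1 | ethyl 4-methylpent-4-enoate | C=C(C)CCC(=O)OCC | starting material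
2 | 4-methylpent-4-enal | C=C(C)CCC=O | intermediate
3 | (4S)-4-benzyl-3-propanoyl-1,3-oxazolidin-2-one | CCC(=O)N1[C@@H](Cc2ccccc2)COC1=O | starting material
4 | dibutylboron Z-enolate of 3 | C/C=C(\OB(CCCC)CCCC)N1[C@@H](Cc2ccccc2)COC1=O | intermediate
5 | (4S)-4-benzyl-3-[(2S,3R)-3-hydroxy-2,6-dimethylhept-6-enoyl]-1,3-oxazolidin-2-one | C=C(C)CC[C@@H](O)[C@H](C)C(=O)N1[C@@H](Cc2ccccc2)COC1=O | intermediate
6 | (2R,3R)-2,6-dimethylhept-6-ene-1,3-diol | C=C(C)CC[C@@H](O)[C@H](C)CO | intermediate
7 | (2R,3R)-1-[tert-butyl(dimethyl)silyl]oxy-2,6-dimethylhept-6-en-3-ol | C=C(C)CC[C@@H](O)[C@H](C)CO[Si](C)(C)C(C)(C)C | intermediate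
8 | (2R,3R)-1-[tert-butyl(dimethyl)silyl]oxy-2,6-dimethylhept-6-en-3-yl methanesulfonate | C=C(C)CC[C@@H](OS(C)(=O)=O)[C@H](C)CO[Si](C)(C)C(C)(C)C | intermediate
9 | (2R,3R)-1-[tert-butyl(dimethyl)silyl]oxy-6-hydroperoxy-6-methoxy-2-methylheptan-3-yl methanesulfonate (C6 epimers) | COC(C)(OO)CC[C@@H](OS(C)(=O)=O)[C@H](C)CO[Si](C)(C)C(C)(C)C | intermediate
10 | tert-butyl{(2R)-2-[(3S)-6-methoxy-6-methyl-1,2-dioxan-3-yl]propoxy}dimethylsilane (C6 epimers) | COC1(C)CC[C@@H]([C@H](C)CO[Si](C)(C)C(C)(C)C)OO1 | intermediate
11 | (2R)-2-[(3S)-6-methoxy-6-methyl-1,2-dioxan-3-yl]propan-1-ol (C6 epimers) | COC1(C)CC[C@@H]([C@H](C)CO)OO1 | intermediate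
12 | (2S)-2-[(3S)-6-methoxy-6-methyl-1,2-dioxan-3-yl]propanoic acid (C6 epimers) | COC1(C)CC[C@@H]([C@H](C)C(=O)O)OO1 | intermediate
13 | methyl (2S)-2-[(3S)-6-methoxy-6-methyl-1,2-dioxan-3-yl]propanoate (C6 epimers) | COC1(C)CC[C@@H]([C@H](C)C(=O)OC)OO1 | intermediate
14 | beta-cyclocitral (2,6,6-trimethylcyclohex-1-ene-1-carbaldehyde) | CC1=C(C=O)C(C)(C)CCC1 | starting material
15 | (2,6,6-trimethylcyclohex-1-en-1-yl)methanol | CC1=C(CO)C(C)(C)CCC1 | intermediate
16 | [(1R,6R)-2,2,6-trimethyl-7-oxabicyclo[4.1.0]heptan-1-yl]methanol | OC[C@@]12O[C@]1(C)CCCC2(C)C | intermediate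
17 | (1S)-1-(hydroxymethyl)-2,2-dimethyl-6-methylidenecyclohexan-1-ol | C=C1CCCC(C)(C)[C@@]1(O)CO | intermediate
18 | triethyl{[(1S)-2,2-dimethyl-6-methylidene-1-(triethylsilyloxy)cyclohexyl]methoxy}silane | C=C1CCCC(C)(C)[C@@]1(O[Si](CC)(CC)CC)CO[Si](CC)(CC)CC | intermediate
19 | (1S)-2,2-dimethyl-6-methylidene-1-(triethylsilyloxy)cyclohexane-1-carbaldehyde | C=C1CCCC(C)(C)[C@@]1(O[Si](CC)(CC)CC)C=O | intermediate
20 | {[(1S)-1-ethenyl-2,2-dimethyl-6-methylidenecyclohexyl]oxy}triethylsilane | C=C1CCCC(C)(C)[C@@]1(O[Si](CC)(CC)CC)C=C | intermediate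
21 | chlorobis(cyclopentadienyl){2-[(1S)-2,2-dimethyl-6-methylidene-1-(triethylsilyloxy)cyclohexyl]ethyl}zirconium | C=C1CCCC(C)(C)[C@@]1(O[Si](CC)(CC)CC)CC[Zr](Cl)(C1C=CC=C1)C1C=CC=C1 | intermediate
22 | triethyl{[(1S)-1-(2-iodoethyl)-2,2-dimethyl-6-methylidenecyclohexyl]oxy}silane | C=C1CCCC(C)(C)[C@@]1(O[Si](CC)(CC)CC)CCI | intermediate
23 | bis{2-[(1S)-2,2-dimethyl-6-methylidene-1-(triethylsilyloxy)cyclohexyl]ethyl}zinc | C=C1CCCC(C)(C)[C@@]1(O[Si](CC)(CC)CC)CC[Zn]CC[C@@]1(O[Si](CC)(CC)CC)C(=C)CCCC1(C)C | intermediate
24 | cyclic peroxycarbenium triflate (C6=O1(+) of ring B, C3 arm unchanged) | CC1=[O+]O[C@@H](CC1)[C@H](C)C(=O)OC.[O-]S(=O)(=O)C(F)(F)F | intermediate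
25 | methyl (2S)-2-[(3S,6R)-6-{2-[(1S)-2,2-dimethyl-6-methylidene-1-(triethylsilyloxy)cyclohexyl]ethyl}-6-methyl-1,2-dioxan-3-yl]propanoate | C=C1CCCC(C)(C)[C@@]1(O[Si](CC)(CC)CC)CC[C@@]1(C)CC[C@@H]([C@H](C)C(=O)OC)OO1 | intermediate
26 | methyl (2S)-2-[(3S,6R)-6-{2-[(1S)-1-hydroxy-2,2-dimethyl-6-methylidenecyclohexyl]ethyl}-6-methyl-1,2-dioxan-3-yl]propanoate | C=C1CCCC(C)(C)[C@@]1(O)CC[C@@]1(C)CC[C@@H]([C@H](C)C(=O)OC)OO1 | target

**Step count:** 17 steps in total. The longest linear sequence is 10 steps (steps 1–8, 16, 17).

**Steps most likely to fail**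

Step 16. Alkyl transfer from zinc may lose against several processes:
- beta-hydride transfer from the zinc alkyl to the cation;
- proton loss from the cation to a vinyl peroxide;
- ring-opening ionisation or Lewis-acid-induced O–O heterolysis.

Facial selectivity may also erode if the ester carbonyl takes part. In the fallback the same CH2–C6 bond is made with a pi-nucleophile of the class already documented for peroxycarbenium ions, and the activating group is removed afterwards. The fallback sets out from 22. Magnesium insertion (Mg, Et2O) gives the alkylmagnesium iodide F1, and CO2 converts it into the propanoic acid F2. LiN(iPr)2 (2.2 equiv) followed by TMSCl gives the bis(trimethylsilyl) ketene acetal F3. F3 and 13 are joined with TMSOTf in CH2Cl2 at −78 °C, a Mukaiyama-type substitution of a 3-alkoxy-1,2-dioxane with the same axial attack. Aqueous work-up should give the chain-carboxylated coupling product F4 as epimers at the carbon that is a plain CH2 in the target. DCC and N-hydroxypyridine-2-thione give the Barton ester F5. Photolysis with a high concentration of t-BuSH (Barton reductive decarboxylation) comes back to the route at 25. Hydrogen transfer must be fast here, because it has to outrun closure of the beta-peroxyalkyl radical to an epoxide.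

Step 6. The peroxide anion may act as a base on the hindered secondary mesylate (E2 loss of the leaving group). Alternatively the substitution may be so slow that the hydroperoxy ketal decays first. The fallback changes the electrophile from a sulfonate under basic conditions to a strained ether under acid catalysis, using the known intramolecular hydroperoxide–oxetane cyclisation. It sets out from 6. TsCl in pyridine gives the primary monotosylate F6. KOt-Bu closes the 2,3-disubstituted oxetane F7, which retains the C3 configuration because the C3–O bond is not touched. Ozonolysis in CH2Cl2/MeOH gives the oxetanyl hydroperoxy ketal F8. Catalytic Yb(OTf)3 should trigger 6-exo opening of the oxetane at its substituted carbon with inversion. This comes back to the route at 11 and bypasses steps 4, 5 and 7.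

Step 15. Hydrozirconation of the neopentyl-type vinyl group may be sluggish, so that addition to the ring alkene or loss of the allylic silyloxy group competes. The fallback builds the terminal carbon at the carbonyl oxidation level, so no alkene has to be distinguished from another. It sets out from 19. Wittig reaction with Ph3P=CHOCH3 (from the phosphonium chloride and KOt-Bu) gives the methyl enol ether F9. Mild hydrolysis (pyridinium tosylate, wet acetone) gives the homologous aldehyde F10, and NaBH4 gives the primary alcohol F11. An Appel iodination (I2, PPh3, imidazole) comes back to the route at 22.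

**Further compounds**
F1 | step 16 | {2-[(1S)-2,2-dimethyl-6-methylidene-1-(triethylsilyloxy)cyclohexyl]ethyl}magnesium iodide | C=C1CCCC(C)(C)[C@@]1(O[Si](CC)(CC)CC)CC[Mg]I
F2 | step 16 | 3-[(1S)-2,2-dimethyl-6-methylidene-1-(triethylsilyloxy)cyclohexyl]propanoic acid | C=C1CCCC(C)(C)[C@@]1(O[Si](CC)(CC)CC)CCC(=O)O
F3 | step 16 | bis(trimethylsilyl) ketene acetal of F2 | C=C1CCCC(C)(C)[C@@]1(O[Si](CC)(CC)CC)CC=C(O[Si](C)(C)C)O[Si](C)(C)C
F4 | step 16 | 25 carrying CO2H on the chain carbon next to C6 (both epimers at that carbon) | C=C1CCCC(C)(C)[C@@]1(O[Si](CC)(CC)CC)CC(C(=O)O)[C@@]1(C)CC[C@@H]([C@H](C)C(=O)OC)OO1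
F5 | step 16 | N-acyloxypyridine-2-thione (Barton ester) of F4 | C=C1CCCC(C)(C)[C@@]1(O[Si](CC)(CC)CC)CC(C(=O)ON1C=CC=CC1=S)[C@@]1(C)CC[C@@H]([C@H](C)C(=O)OC)OO1
F6 | step 6 | (2R,3R)-3-hydroxy-2,6-dimethylhept-6-en-1-yl 4-methylbenzenesulfonate | C=C(C)CC[C@@H](O)[C@H](C)COS(=O)(=O)c1ccc(C)cc1
F7 | step 6 | (2R,3R)-3-methyl-2-(3-methylbut-3-en-1-yl)oxetane | C=C(C)CC[C@H]1OC[C@H]1C
F8 | step 6 | (2R,3R)-2-(3-hydroperoxy-3-methoxybutyl)-3-methyloxetane (ketal epimers) | COC(C)(OO)CC[C@H]1OC[C@H]1C
F9 | step 15 | triethyl{[(1S)-1-(2-methoxyethenyl)-2,2-dimethyl-6-methylidenecyclohexyl]oxy}silane (E/Z mixture) | C=C1CCCC(C)(C)[C@@]1(O[Si](CC)(CC)CC)C=COC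
F10 | step 15 | 2-[(1S)-2,2-dimethyl-6-methylidene-1-(triethylsilyloxy)cyclohexyl]acetaldehyde | C=C1CCCC(C)(C)[C@@]1(O[Si](CC)(CC)CC)CC=O
F11 | step 15 | 2-[(1S)-2,2-dimethyl-6-methylidene-1-(triethylsilyloxy)cyclohexyl]ethan-1-ol | C=C1CCCC(C)(C)[C@@]1(O[Si](CC)(CC)CC)CCO
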